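**Plan**
1. Retrosynthetic cuts: after the three silyl ethers are removed, C4–C5 (ring A) and C9–C10 (ring B) of the trans-decalin are cut together. This leads back to an acyclic epoxy-diene-allylsilane that already carries the finished lactone. The chain is then cut at C5–C6 (Negishi coupling), C12–C13 (aldol), O–C16 (lactonisation), C8–C17 (nickel coupling) and C3=C4 (Wittig).
2. Enabling feature: in rings A and B the atoms C4, C5=C10 and C9=C8 stand in 1,5-diene (polyprenoid) spacing. The equatorial C3–OH flanks quaternary C4 (a latent C3–C4 epoxide), and the exocyclic C8=C17 methylene is the footprint of a C17 silyl group. Both carbocycles can therefore be closed in one biosynthesis-like cationic cascade.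
3. Forward order: the lactone ring is closed first (fragment B, C6–C9 and C11–C17). Fragment B is joined to fragment A (C1–C5, C10, C18–C20) at C5–C6. The cascade then closes ring A and, as the last ring, ring B; global desilylation ends the route.
4. Stereochemistry: C14 is bought (malic-acid-derived dioxolane 11). C12 and C13 come from an Evans syn-aldol, and C3 and C4 from a Katsuki–Sharpless epoxidation of a Z-allylic alcohol. In the key step C4 (inversion), C5, C10 and C9 are relayed from that epoxide and from the two alkene geometries through a chair–chair array.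

Key step: step 17

Remark: the atom numbers C1–C20 are the labdane numbers of the target (C3 carbinol, C4 quaternary, C8=C17 methylene, C12 side-chain carbinol, C13–C16 lactone) and are used for all intermediates. TBS = tert-butyldimethylsilyl, TES = triethylsilyl.

**Fragment A**

Step 1
Reactants: 1 5-iodopent-1-yne
Product: 2 (pent-4-yn-1-yl)triphenylphosphonium iodide
Conditions: PPh3, MeCN, reflux
Reagents that add atoms: triphenylphosphine c1ccc(cc1)P(c1ccccc1)c1ccccc1
Why: SN2 quaternisation of the phosphine by the primary iodide (phosphonium salt formation for a Wittig reaction); no stereocentre is involved.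

Step 2
Reactants: 2 (pent-4-yn-1-yl)triphenylphosphonium iodide; 3 1-[(tert-butyldimethylsilyl)oxy]propan-2-one
Product: 5 (Z)-tert-butyldimethyl[(2-methylhept-2-en-6-yn-1-yl)oxy]silane, via phosphonium ylide 4 (not isolated)
Conditions: KN(SiMe3)2, THF–HMPA, −78 °C; then 3, −78 °C → rt
Reagents that add atoms: none
Why: Wittig reaction of a non-stabilised ylide with an alpha-silyloxy ketone, a pairing known to give the Z-trisubstituted allylic ether under kinetic control because the oxaphosphetane forms with the ylide chain syn to the oxygenated arm; this geometry later becomes the C4 configuration.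

Step 3
Reactants: 5 (Z)-enyne silyl ether
Product: 7 tert-butyl{[(2Z,6E)-7-iodo-2,6-dimethylhepta-2,6-dien-1-yl]oxy}dimethylsilane, via alkenyldimethylalane 6 (not isolated)
Conditions: Me3Al (2 equiv), Cp2ZrCl2 (0.25 equiv), CH2Cl2, 0 °C → rt; then I2, THF, −30 °C
Reagents that add atoms: trimethylaluminium C[Al](C)C; iodine II
Why: Negishi zirconium-catalysed carboalumination adds methyl (to the internal carbon C10) and aluminium syn across the terminal alkyne, and iodinolysis with retention should give the E-iodoalkene while the trisubstituted alkene and the silyl ether stay inert.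

Step 4
Reactants: 7 (2Z,6E)-iodo diene silyl ether
Product: 8 (2Z,6E)-7-iodo-2,6-dimethylhepta-2,6-dien-1-ol
Conditions: Bu4NF, THF, 0 °C
Reagents that add atoms: none
Why: Fluoride-induced desilylation frees the allylic alcohol that must direct the epoxidation; the iodoalkene is inert to fluoride.

Step 5
Reactants: 8 (2Z,6E)-iodo dienol
Product: 9 {(2S,3R)-3-[(E)-4-iodo-3-methylbut-3-en-1-yl]-2-methyloxiran-2-yl}methanol
Conditions: Ti(OiPr)4 (10 mol %), L-(+)-diethyl tartrate (12 mol %), t-BuOOH (decane), 4 Å MS, CH2Cl2, −20 °C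
Reagents that add atoms: tert-butyl hydroperoxide CC(C)(C)OO
Why: Katsuki–Sharpless asymmetric epoxidation, in which the titanium–tartrate complex binds the allylic alcohol and with the L-(+)-tartrate delivers oxygen to the face that gives the (2S,3R)-epoxy alcohol; this sets C3 (R) and the pre-inversion C4 centre and leaves the electron-poor iodoalkene untouched.

Step 6
Reactants: 9 epoxy alcohol
Product: 10 fragment A: tert-butyl({(2S,3R)-3-[(E)-4-iodo-3-methylbut-3-en-1-yl]-2-methyloxiran-2-yl}methoxy)dimethylsilane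
Conditions: TBSCl, imidazole, DMF, 0 °C → rt
Reagents that add atoms: tert-butyldimethylsilyl chloride CC(C)(C)[Si](C)(C)Cl
Why: Standard silyl ether protection masks the C19 hydroxyl so that it can neither quench the organozinc reagent nor trap a cation later.

**Fragment C**

Step 7
Reactants: 11 (S)-2-(2,2-dimethyl-1,3-dioxolan-4-yl)ethan-1-ol
Product: 12 (S)-2-(2,2-dimethyl-1,3-dioxolan-4-yl)acetic acid
Conditions: TEMPO (cat.), NaClO2, NaOCl (cat.), MeCN–phosphate buffer (pH 6.7), 35 °C; work-up at pH 4
Reagents that add atoms: sodium chlorite [Na+].[O-]Cl=O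
Why: TEMPO/chlorite oxidation (oxoammonium step, then Pinnick-type step) at buffered pH takes the primary alcohol to the acid without opening the acetonide or touching the purchased C14 stereocentre.

Step 8
Reactants: 12 dioxolane acetic acid; 13 (R)-4-benzyloxazolidin-2-one
Product: 15 fragment C: (R)-4-benzyl-3-{2-[(S)-2,2-dimethyl-1,3-dioxolan-4-yl]acetyl}oxazolidin-2-one, via mixed pivalic anhydride 14 (not isolated)
Conditions: t-BuCOCl, Et3N, THF, −20 °C; then 13, LiCl, −20 °C → rt
Reagents that add atoms: none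
Why: N-acylation of the oxazolidinone by the LiCl-assisted mixed-anhydride method, with attack at the less hindered carbonyl of 14.

**Fragment B**

Step 9
Reactants: 16 2,3-dihydrofuran
Product: 19 tert-butyl[2-(4,5-dihydrofuran-2-yl)ethoxy]dimethylsilane, via 5-lithio-2,3-dihydrofuran 17 (not isolated), via lithium alkoxide 18 (not isolated)
Conditions: t-BuLi, THF, −78 → 0 °C; ethylene oxide, −78 °C → rt; TBSCl, DMAP (cat.), rt
Reagents that add atoms: ethylene oxide C1CO1; tert-butyldimethylsilyl chloride CC(C)(C)[Si](C)(C)Cl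
Why: Vinylic alpha-lithiation of the cyclic enol ether, epoxide opening by the alkenyllithium and O-silylation of the alkoxide in one flask give the C6–C12 chain with the C8–O bond as a latent leaving group.

Step 10
Reactants: 19 5-substituted 2,3-dihydrofuran
Product: 20 (Z)-6-[(tert-butyldimethylsilyl)oxy]-4-[(trimethylsilyl)methyl]hex-3-en-1-ol
Conditions: Me3SiCH2MgCl (3 equiv), NiCl2(PPh3)2 (5 mol %), toluene–Et2O, 80 °C
Reagents that add atoms: (trimethylsilyl)methylmagnesium chloride C[Si](C)(C)C[Mg]Cl
Why: Nickel-catalysed Kumada-type coupling of an enol ether (Wenkert reaction), in which zerovalent nickel inserts into the alkenyl C8–O bond and the Grignard carbon replaces oxygen with retention, so that CH2SiMe3 ends cis to C11 and the allylsilane geometry needed for an equatorial C9 side chain is fixed.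

Step 11
Reactants: 20 allylsilane alcohol
Product: 21 (Z)-6-[(tert-butyldimethylsilyl)oxy]-4-[(trimethylsilyl)methyl]hex-3-enal
Conditions: Dess–Martin periodinane, pyridine, CH2Cl2, 0 °C
Reagents that add atoms: none
Why: Dess–Martin oxidation with pyridine buffering works under non-enolising conditions, so the beta,gamma-alkene should stay out of conjugation and the allylsilane should stay intact.

Step 12
Reactants: 15 fragment C imide; 21 beta,gamma-unsaturated aldehyde
Product: 23 (R)-4-benzyl-3-{(2S,3S,5Z)-8-[(tert-butyldimethylsilyl)oxy]-2-[(S)-2,2-dimethyl-1,3-dioxolan-4-yl]-3-hydroxy-6-[(trimethylsilyl)methyl]oct-5-enoyl}oxazolidin-2-one, via Z-boron enolate 22 (not isolated)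
Conditions: 15, Bu2BOTf, Et3N, CH2Cl2, −78 → 0 °C; 21, −78 → 0 °C; pH 7 buffer, MeOH, H2O2, 0 °C
Reagents that add atoms: none
Why: Evans syn-aldol, in which soft enolisation gives the Z(O)-boron enolate (its covalent B–O bond disfavours beta-elimination of the dioxolane oxygen) and the Zimmerman–Traxler chair on the enolate face opposite the benzyl group of the (R)-auxiliary sets C13 (S) and C12 (S) in the syn relation of the target.

Step 13
Reactants: 23 Evans adduct
Product: 25 (3S,4S)-3-{(1S,3Z)-1,6-dihydroxy-4-[(trimethylsilyl)methyl]hex-3-en-1-yl}-4-hydroxyoxolan-2-one, via tetraol imide 24 (not isolated)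
Conditions: PPTS (0.3 equiv), MeOH, 45 °C
Reagents that add atoms: none
Why: Mild acid-catalysed transketalisation and primary desilylation free the C15 and C6 hydroxyls, and C15–OH attacks the imide carbonyl C16 in a 5-exo-trig lactonisation that expels the auxiliary and closes the lactone ring without touching C12–C14 or the allylsilane.

Step 14
Reactants: 25 triol lactone
Product: 26 (3S,4S)-4-hydroxy-3-{(1S,3Z)-1-hydroxy-6-iodo-4-[(trimethylsilyl)methyl]hex-3-en-1-yl}oxolan-2-one
Conditions: PPh3, I2, imidazole (pre-mixed), THF, −10 → 0 °C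
Reagents that add atoms: iodine II
Why: Garegg–Samuelsson (Appel-type) iodination, in which the pre-formed iodophosphonium salt activates the unhindered primary C6 hydroxyl much faster than the two secondary ones and pre-mixing leaves no free iodine to attack the allylsilane.

Step 15
Reactants: 26 iodo diol lactone
Product: 27 fragment B: (3S,4S)-4-[(tert-butyldimethylsilyl)oxy]-3-{(1S,3Z)-1-[(tert-butyldimethylsilyl)oxy]-6-iodo-4-[(trimethylsilyl)methyl]hex-3-en-1-yl}oxolan-2-one
Conditions: TBSOTf, 2,6-lutidine, CH2Cl2, −78 → 0 °C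
Reagents that add atoms: tert-butyldimethylsilyl triflate CC(C)(C)[Si](C)(C)OS(=O)(=O)C(F)(F)F
Why: Silyl triflate silylation of both secondary hydroxyls under a hindered, weak base (no E1cB loss of the beta-oxygen) blocks cation trapping and retro-aldol cleavage in the later steps.

**Union, key step and end game**

Step 16
Reactants: 27 fragment B iodide; 10 fragment A iodoalkene
Product: 29 (3S,4S)-4-[(tert-butyldimethylsilyl)oxy]-3-[(1S,3Z,7E)-1-[(tert-butyldimethylsilyl)oxy]-10-[(2R,3S)-3-{[(tert-butyldimethylsilyl)oxy]methyl}-3-methyloxiran-2-yl]-8-methyl-4-[(trimethylsilyl)methyl]deca-3,7-dien-1-yl]oxolan-2-one, via alkylzinc iodide 28 (not isolated)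
Conditions: Zn dust (activated with BrCH2CH2Br and Me3SiCl), THF, 35 °C; then 10, PdCl2(dppf) (5 mol %), THF, rt
Reagents that add atoms: none
Why: Negishi coupling of a homoallylzinc reagent with an iodoalkene (the classical 1,5-diene synthesis), in which direct zinc insertion tolerates lactone and silyl ethers, and oxidative addition to zerovalent palladium, transmetalation and reductive elimination keep the E geometry while dppf suppresses beta-hydride elimination.

Step 17
Reactants: 29 epoxy-diene-allylsilane lactone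
Product: 30 (3S,4S)-4-[(tert-butyldimethylsilyl)oxy]-3-{(1S)-1-[(tert-butyldimethylsilyl)oxy]-2-[(1R,4aS,5R,6R,8aS)-5-{[(tert-butyldimethylsilyl)oxy]methyl}-6-hydroxy-5,8a-dimethyl-2-methylidenedecahydronaphthalen-1-yl]ethyl}oxolan-2-one
Conditions: MeAlCl2 (3 equiv), CH2Cl2, −78 °C; Et3N–MeOH quench, aq. NaHCO3
Reagents that add atoms: none
Why: MeAlCl2 binds the epoxide oxygen, the C5=C10 alkene opens the C4–O bond from the rear in an SN2-like 6-endo closure of ring A, the tertiary C10 cation is captured by C9 of the allylsilane in a 6-endo-trig closure of ring B, and loss of the C17 silyl group from the beta-silyl C8 cation ends the cascade as the C8=C17 methylene; this is an epoxide-initiated, allylsilane-terminated cationic polyene cyclisation of the Stork–Eschenmoser type, the laboratory copy of the copalyl-diphosphate-synthase-type cyclisation. C3 keeps its configuration, and its O–Al group takes the equatorial site of a chair–chair array, which fixes the absolute sense of folding. C4 is set by inversion, so the Z-disposed CH2OTBS arm becomes axial and the methyl group equatorial, a transfer that a planar radical at C4 could not give. Anti addition across the E C5=C10 alkene gives the trans ring fusion (C5–H and C20 anti), and the C8=C9 geometry (C7 trans to C11) places the C11 side chain equatorial at C9. The step needs opening at C4 rather than C3, complete propagation and exocyclic termination, which are secured by the tertiary cation-stabilising C4, the pre-organised 1,5-diene spacing and the beta-silicon effect, while the methyl–aluminium bond scavenges protons that would protodesilylate the terminator. The excess of Lewis acid saturates the lactone carbonyl, and the silyl ethers keep the C12, C14 and C19 oxygens from trapping the cations.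

Step 18
Reactants: 30 cyclised tris(silyl ether)
Product: 31 target: (3S,4S)-4-hydroxy-3-{(1S)-1-hydroxy-2-[(1R,4aS,5R,6R,8aS)-6-hydroxy-5-(hydroxymethyl)-5,8a-dimethyl-2-methylidenedecahydronaphthalen-1-yl]ethyl}oxolan-2-one
Conditions: HF·pyridine, pyridine, THF, 0 °C → rt
Reagents that add atoms: none
Why: Global fluoride desilylation under buffered, mildly acidic conditions avoids the E1cB elimination or retro-aldol cleavage that basic fluoride could cause in the beta-hydroxy lactone and leaves all stereocentres and the exocyclic alkene untouched.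

**Compound list**
1 | 5-iodopent-1-yne | C#CCCCI | starting material
2 | (pent-4-yn-1-yl)triphenylphosphonium iodide | C#CCCC[P+](c1ccccc1)(c1ccccc1)c1ccccc1.[I-] | intermediate
3 | 1-[(tert-butyldimethylsilyl)oxy]propan-2-one | CC(=O)CO[Si](C)(C)C(C)(C)C | starting material
4 | pent-4-yn-1-ylidene(triphenyl)phosphorane | C#CCCC=P(c1ccccc1)(c1ccccc1)c1ccccc1 | intermediate
5 | (Z)-tert-butyldimethyl[(2-methylhept-2-en-6-yn-1-yl)oxy]silane | C#CCC/C=C(/C)CO[Si](C)(C)C(C)(C)C | intermediate
6 | {(1E,5Z)-7-[(tert-butyldimethylsilyl)oxy]-2,6-dimethylhepta-1,5-dien-1-yl}dimethylalane | C[Al](C)/C=C(\C)CC/C=C(/C)CO[Si](C)(C)C(C)(C)C | intermediate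
7 | tert-butyl{[(2Z,6E)-7-iodo-2,6-dimethylhepta-2,6-dien-1-yl]oxy}dimethylsilane | I/C=C(\C)CC/C=C(/C)CO[Si](C)(C)C(C)(C)C | intermediate
8 | (2Z,6E)-7-iodo-2,6-dimethylhepta-2,6-dien-1-ol | I/C=C(\C)CC/C=C(/C)CO | intermediate
9 | {(2S,3R)-3-[(E)-4-iodo-3-methylbut-3-en-1-yl]-2-methyloxiran-2-yl}methanol | I/C=C(\C)CC[C@H]1O[C@@]1(C)CO | intermediate
10 | fragment A, TBS ether of 9 | I/C=C(\C)CC[C@H]1O[C@@]1(C)CO[Si](C)(C)C(C)(C)C | intermediate
11 | (S)-2-(2,2-dimethyl-1,3-dioxolan-4-yl)ethan-1-ol | OCC[C@H]1COC(C)(C)O1 | starting material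
12 | (S)-2-(2,2-dimethyl-1,3-dioxolan-4-yl)acetic acid | OC(=O)C[C@H]1COC(C)(C)O1 | intermediate
13 | (R)-4-benzyloxazolidin-2-one | O=C1N[C@H](Cc2ccccc2)CO1 | starting material
14 | (S)-2-(2,2-dimethyl-1,3-dioxolan-4-yl)acetic pivalic anhydride | CC(C)(C)C(=O)OC(=O)C[C@H]1COC(C)(C)O1 | intermediate
15 | fragment C, (R)-4-benzyl-3-{2-[(S)-2,2-dimethyl-1,3-dioxolan-4-yl]acetyl}oxazolidin-2-one | O=C(C[C@H]1COC(C)(C)O1)N1[C@H](Cc2ccccc2)COC1=O | intermediate
16 | 2,3-dihydrofuran | C1=COCC1 | starting material
17 | 5-lithio-2,3-dihydrofuran | [Li]C1=CCCO1 | intermediate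
18 | lithium 2-(4,5-dihydrofuran-2-yl)ethan-1-olate | [Li]OCCC1=CCCO1 | intermediate
19 | tert-butyl[2-(4,5-dihydrofuran-2-yl)ethoxy]dimethylsilane | CC(C)(C)[Si](C)(C)OCCC1=CCCO1 | intermediate
20 | (Z)-6-[(tert-butyldimethylsilyl)oxy]-4-[(trimethylsilyl)methyl]hex-3-en-1-ol | OCC/C=C(/CCO[Si](C)(C)C(C)(C)C)C[Si](C)(C)C | intermediate
21 | (Z)-6-[(tert-butyldimethylsilyl)oxy]-4-[(trimethylsilyl)methyl]hex-3-enal | O=CC/C=C(/CCO[Si](C)(C)C(C)(C)C)C[Si](C)(C)C | intermediate
22 | Z(O)-dibutylboron enolate of 15 | CCCCB(CCCC)O/C(=C\[C@H]1COC(C)(C)O1)N1[C@H](Cc2ccccc2)COC1=O | intermediate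
23 | Evans syn-aldol adduct (12S,13S,14S; R auxiliary) | C[Si](C)(C)C/C(CCO[Si](C)(C)C(C)(C)C)=C\C[C@H](O)[C@@H]([C@H]1COC(C)(C)O1)C(=O)N1[C@H](Cc2ccccc2)COC1=O | intermediate
24 | tetraol imide (C6, C12, C14, C15 hydroxyls free) | C[Si](C)(C)C/C(CCO)=C\C[C@H](O)[C@@H]([C@H](O)CO)C(=O)N1[C@H](Cc2ccccc2)COC1=O | intermediate
25 | (3S,4S)-3-{(1S,3Z)-1,6-dihydroxy-4-[(trimethylsilyl)methyl]hex-3-en-1-yl}-4-hydroxyoxolan-2-one | C[Si](C)(C)C/C(CCO)=C\C[C@H](O)[C@@H]1C(=O)OC[C@H]1O | intermediate
26 | (3S,4S)-4-hydroxy-3-{(1S,3Z)-1-hydroxy-6-iodo-4-[(trimethylsilyl)methyl]hex-3-en-1-yl}oxolan-2-one | C[Si](C)(C)C/C(CCI)=C\C[C@H](O)[C@@H]1C(=O)OC[C@H]1O | intermediate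
27 | fragment B, 12,14-bis-TBS ether of 26 | C[Si](C)(C)C/C(CCI)=C\C[C@H](O[Si](C)(C)C(C)(C)C)[C@@H]1C(=O)OC[C@H]1O[Si](C)(C)C(C)(C)C | intermediate
28 | alkylzinc iodide from 27 (zinc at C6) | C[Si](C)(C)C/C(CC[Zn]I)=C\C[C@H](O[Si](C)(C)C(C)(C)C)[C@@H]1C(=O)OC[C@H]1O[Si](C)(C)C(C)(C)C | intermediate
29 | cyclisation precursor: (3R,4S)-epoxide, 5E and 8Z alkenes, C17 silane, 12S,13S,14S lactone | C[Si](C)(C)C/C(CC/C=C(\C)CC[C@H]1O[C@@]1(C)CO[Si](C)(C)C(C)(C)C)=C\C[C@H](O[Si](C)(C)C(C)(C)C)[C@@H]1C(=O)OC[C@H]1O[Si](C)(C)C(C)(C)C | intermediate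
30 | 12,14,19-tris-TBS ether of the target | C=C1CC[C@@H]2[C@](C)(CO[Si](C)(C)C(C)(C)C)[C@H](O)CC[C@@]2(C)[C@@H]1C[C@H](O[Si](C)(C)C(C)(C)C)[C@@H]1C(=O)OC[C@H]1O[Si](C)(C)C(C)(C)C | intermediate
31 | CNP0113086.2 | C=C1CC[C@@H]2[C@](C)(CO)[C@H](O)CC[C@@]2(C)[C@@H]1C[C@H](O)[C@@H]1C(=O)OC[C@H]1O | target

**Step count**
Total step count: 18. Longest linear sequence: 10 steps (steps 9–18, from 2,3-dihydrofuran).

**Steps most likely to fail**

Step 17. The cascade may stall after ring A. It may also divert by a 1,2-hydride shift from C3 to C4 or a semipinacol shift, because the CH2OTBS arm retards C4–O ionisation. Lewis acid and silyl groups may also be lost to the oxygen-rich side chain, followed by cation trapping.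

The concerted opening at C4 has to be kept, since it alone transfers the Z geometry, so the fallback changes the substrate and takes the Lewis-basic side chain out of the cyclisation. It sets out from alcohol 20, uses 10 and 22, and rejoins the route at 31. Alcohol 20 is esterified with pivaloyl chloride and pyridine to the silyl ether pivalate F1. The primary silyl ether is methanolysed (PPTS, MeOH) to the hydroxy pivalate F2, which is converted by PPh3, I2 and imidazole into the iodo pivalate F3. Zinc insertion gives the alkylzinc iodide F4, and Negishi coupling with 10 as in step 16 gives the lactone-free epoxy allylsilane F5. The MeAlCl2 cascade on this simpler substrate should give the decalin pivalate F6. TBSOTf and 2,6-lutidine give the 3,19-bis(silyl ether) F7, iBu2AlH (CH2Cl2, −78 °C) frees the primary alcohol F8, and Dess–Martin oxidation gives the C12 aldehyde F9. The Evans syn-aldol with boron enolate 22 gives the decalin aldol adduct F10. Aqueous HF in MeCN then removes the acetonide and both silyl groups, with lactonisation, to give 31.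

Step 16. Zinc insertion may be slow, the alkylzinc may be protonated, the alkylpalladium species may lose a beta-hydride, or ZnI2 may open the trisubstituted epoxide.

The fallback avoids any preformed organometal. It sets out from 27 and 10 and rejoins the route at 29. Both iodides are used as electrophiles in a nickel-catalysed reductive cross-electrophile coupling (NiI2, 10 mol %, 4,4'-di-tert-butyl-2,2'-bipyridine, Mn powder, DMA, rt). In this coupling the alkyl radical from 27 is captured by the alkenylnickel species from 10 with retention of alkene geometry. No new compound arises (F0).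

Step 12. Enolisation may trigger beta-elimination of the dioxolane oxygen, the alkene of 21 may migrate into conjugation, or the C14 centre may erode the facial selectivity of the auxiliary.

The fallback uses the intact lactone as the nucleophile and sets C12 by a reagent-controlled reduction. It sets out from aldehyde 21 and rejoins the route at 25. Purchased (S)-3-hydroxy-gamma-butyrolactone F11 is silylated (TESCl, imidazole) to the TES-protected lactone F12. LiN(iPr)2 (THF, −78 °C) gives the lithium enolate F13, which adds to 21 anti to the C14 silyloxy group to give the aldol F14 as a mixture of C12 epimers. Dess–Martin oxidation gives the beta-keto lactone F15, whose C13 stays trans to C14 by equilibration. Corey–Bakshi–Shibata reduction ((R)-Me-CBS oxazaborolidine, catecholborane, toluene, −78 °C) gives the 12S alcohol F16. PPTS in MeOH then removes the TES and primary TBS groups to give 25.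

**Further compounds**
F1 | step 17 | (Z)-6-[(tert-butyldimethylsilyl)oxy]-4-[(trimethylsilyl)methyl]hex-3-en-1-yl pivalate | CC(C)(C)C(=O)OCC/C=C(/CCO[Si](C)(C)C(C)(C)C)C[Si](C)(C)C
F2 | step 17 | (Z)-6-hydroxy-4-[(trimethylsilyl)methyl]hex-3-en-1-yl pivalate | CC(C)(C)C(=O)OCC/C=C(/CCO)C[Si](C)(C)C
F3 | step 17 | (Z)-6-iodo-4-[(trimethylsilyl)methyl]hex-3-en-1-yl pivalate | CC(C)(C)C(=O)OCC/C=C(/CCI)C[Si](C)(C)C
F4 | step 17 | alkylzinc iodide from F3 | CC(C)(C)C(=O)OCC/C=C(/CC[Zn]I)C[Si](C)(C)C
F5 | step 17 | lactone-free epoxy-diene-allylsilane pivalate | CC(C)(C)C(=O)OCC/C=C(/CC/C=C(\C)CC[C@H]1O[C@@]1(C)CO[Si](C)(C)C(C)(C)C)C[Si](C)(C)C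
F6 | step 17 | 2-[(1R,4aS,5R,6R,8aS)-5-{[(tert-butyldimethylsilyl)oxy]methyl}-6-hydroxy-5,8a-dimethyl-2-methylidenedecahydronaphthalen-1-yl]ethyl pivalate | C=C1CC[C@@H]2[C@](C)(CO[Si](C)(C)C(C)(C)C)[C@H](O)CC[C@@]2(C)[C@@H]1CCOC(=O)C(C)(C)C
F7 | step 17 | 3-O-TBS ether of F6 | C=C1CC[C@@H]2[C@](C)(CO[Si](C)(C)C(C)(C)C)[C@H](O[Si](C)(C)C(C)(C)C)CC[C@@]2(C)[C@@H]1CCOC(=O)C(C)(C)C
F8 | step 17 | 3,19-bis-TBS decalin ethanol (C12 alcohol) | C=C1CC[C@@H]2[C@](C)(CO[Si](C)(C)C(C)(C)C)[C@H](O[Si](C)(C)C(C)(C)C)CC[C@@]2(C)[C@@H]1CCO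
F9 | step 17 | 3,19-bis-TBS decalin acetaldehyde (C12 aldehyde) | C=C1CC[C@@H]2[C@](C)(CO[Si](C)(C)C(C)(C)C)[C@H](O[Si](C)(C)C(C)(C)C)CC[C@@]2(C)[C@@H]1CC=O
F10 | step 17 | Evans syn-aldol adduct of F9 and 22 | C=C1CC[C@@H]2[C@](C)(CO[Si](C)(C)C(C)(C)C)[C@H](O[Si](C)(C)C(C)(C)C)CC[C@@]2(C)[C@@H]1C[C@H](O)[C@@H]([C@H]1COC(C)(C)O1)C(=O)N1[C@H](Cc2ccccc2)COC1=O
F0 | step 16 | none | none
F11 | step 12 | (S)-3-hydroxy-gamma-butyrolactone (purchased) | O=C1C[C@H](O)CO1
F12 | step 12 | (S)-4-[(triethylsilyl)oxy]oxolan-2-one | O=C1C[C@H](O[Si](CC)(CC)CC)CO1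
F13 | step 12 | lithium enolate of F12 | [Li]OC1=C[C@H](O[Si](CC)(CC)CC)CO1
F14 | step 12 | lactone aldol adduct, C12 epimers, C13/C14 trans | C[Si](C)(C)C/C(CCO[Si](C)(C)C(C)(C)C)=C\CC(O)[C@@H]1C(=O)OC[C@H]1O[Si](CC)(CC)CC
F15 | step 12 | C12 beta-keto lactone | C[Si](C)(C)C/C(CCO[Si](C)(C)C(C)(C)C)=C\CC(=O)[C@@H]1C(=O)OC[C@H]1O[Si](CC)(CC)CC
F16 | step 12 | 12S alcohol (6-O-TBS, 14-O-TES) | C[Si](C)(C)C/C(CCO[Si](C)(C)C(C)(C)C)=C\C[C@H](O)[C@@H]1C(=O)OC[C@H]1O[Si](CC)(CC)CC
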